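Za at 75 % of the charge after 30.0 s, in both runs despite their different Zb charges, was where I started. Za reacts with Zb towards the bis adduct Zf, and what has reacted is one minus the Za fraction, so the Zf readings near zero told me little.

| setting | zeta | alpha | Monday's | Tuesday's |
|---|---|---|---|---|
| Za | 0.25 M | 0.25 M | 0.25 M | 0.25 M |
| Zb | 0.84 equiv | 1.3 equiv | 1.20 equiv | 1.80 equiv |
| remark | run made earlier | run made earlier |  |  |
| time |  |  | 2.0 min | 2.0 min |

| run | time / s | Za / % | Zf / % |
|---|---|---|---|
| zeta | 10.0 | 94 | 0 |
| zeta | 15.0 | 87 | 1 |
| zeta | 30.0 | 75 | 0 |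
| zeta | 60.0 | 65 | 1 |
| alpha | 10.0 | 89 | 0 |
| alpha | 15.0 | 87 | 1 |
| alpha | 30.0 | 75 | 0 |
| alpha | 40.0 | 68 | 0 |
| alpha | 60.0 | 54 | 0 |

(each reading ± 2 percentage points)

1. part of the Za that has reacted at the end, Monday's
2. part of the Za that has reacted at the end, Tuesday's
3. what raising the equivalents of Zb from its lowest to its highest value here does to the part of the Za that has reacted (changes below 5 percentage points count as none) (it falls / no change / it rises)

- what has gone from Za into another species counts as reacted, even if it can come back
- a reading or a percentage of Zf counts all its forms, free or not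
- a reading of Za is of its free form alone

I worked in logarithms. The decade rate is a pseudo-first-order constant in base ten: the decades of free Za lost per minute, the log of charge over reading, divided by time. Zeta, with less Zb than either new flask, gave 0.187 min⁻¹ at 60.0 s, the floor rate. Over 2.0 min that leaves a floor of 57.7 % reacted, and the reading's scatter moves this by about 2.6 percentage points.

Alpha's last reading gave 0.268 min⁻¹, a ceiling of 70.8 %, which I held as an estimate, since alpha was charged with less Zb than Tuesday's. Zeta held more Za than alpha at 60.0 s, so I expected a rise with Zb.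

The forecast gave 55 % and 69 % and said it rises, holding that zeta “seems to be running out of Zb”. Its first figure lay below my floor, its second just under my ceiling.

Monday's gave 59.1 % and Tuesday's 67.2 %, so with the higher Zb charge the answer was it rises, by 8.1 points, and both lay inside the bracket.

    Za + Zb → Ze + Zc (k = 0.0127 L mol⁻¹ s⁻¹)
    Zb + Ze → Zf + Zc (k = 0.00382 L mol⁻¹ s⁻¹)
    Za + Zc ⇌ Zg, settled at all times (K = 3.39 L mol⁻¹)
    Za + Zf ⇌ Zh, settled at all times (K = 6.99 L mol⁻¹)
    Za ⇌ Zd (K = 0.968, k = 0.00481 s⁻¹)

At 2.00 min, Monday's held less of its Za, 41 %, than of its Zb, 77 %. That Za is a decade rate of 0.194 min⁻¹, level with the floor rate. Carried to the same flask read at 5.0 min, the floor rate gives 11.6 % of the Za left, but that flask held more: 24 %, a decade rate of 0.124 min⁻¹.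

All runs stem from a simulated flask from invented constants, noise included.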